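Readings and results were generated by integration on assumed constants, and the scatter is random.

- 3 questions stand on these two flasks: which of north and east ends higher in target, and what each one ends at.

* which of the two ends with the higher amount of target, in percent of the substrate charged ("neither" if they lie within 2 percentage points) (north / east / neither)
* target at the end, in percent of the substrate charged, north
* target at the end, in percent of the substrate charged, east

common to all: substrate 0.29 M
- noon: coupling partner 0.29 M (in portions, 4); temperature 5 °C; run made earlier; portions every 1.0 h
- midnight: coupling partner 0.43 M (in portions, 4); temperature 20 °C; run made earlier; portions every 1.0 h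
- north: coupling partner 0.580 M (in portions, 4); at 10 °C throughout; the portions of coupling partner follow each other after 0.60 h, the first at the start; time 4.0 h
- east: coupling partner 0.580 M (in portions, 4); at 10 °C until 2.0 h, from then on at 30 °C; the portions of coupling partner follow each other after 1.0 h, the first at the start; time 4.0 h

| noon: time / h | noon: target / % | midnight: time / h | midnight: target / % |
|---|---|---|---|
| 1.00 | 2 | 0.667 | 0 |
| 2.00 | 5 | 1.33 | 8 |
| 3.00 | 7 | 2.00 | 15 |
| 4.00 | 9 | 2.50 | 13 |
| 5.00 | 10 | 3.00 | 16 |

(standard deviation of a reading: 1.5 percentage points)

- on the list of suspects stand: coupling partner + tight pair -> target; tight pair <-> loose pair; substrate <-> tight pair; substrate <-> dormant form; tight pair -> side product; coupling partner + loose pair -> isomer of the product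

- I treat substrate and its pairs as one pool that coupling partner turns into target, pseudo-first-order at a given partner level. The fraction of substrate not yet target then falls as e^(−N), where N is the capture number, κ times E.
- E, the exposure, is the whole charge of coupling partner times the time less the average wait of a portion, with nothing subtracted for use. κ, the capture constant, belongs to one temperature.
- The noon run has E = 60.9 M·min and target 10%, so κ = 0.104 M⁻¹ h⁻¹. The midnight run has E = 38.7 M·min and target 16%, so κ = 0.270 M⁻¹ h⁻¹.
- Those readings scatter by 1.5 percentage points, so the factor 2.60 between the runs is itself a reading. I let κ grow by the same factor per equal step of temperature, which gives 0.143 M⁻¹ h⁻¹ at 10 °C and 0.512 M⁻¹ h⁻¹ at 30 °C.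
- N starts in both flasks with slope 0.0207 h⁻¹. At 2.0 h north stands at 0.0911 and east at 0.0621, lower because east's portions come later.
- That time is east's knee: its slope jumps to 0.223 h⁻¹, steeper than north's 0.0828 h⁻¹, so in my reckoning east crosses north at 2.21 h.
- At the end north has N = 0.257, so target 22.6%. East's capture number, κ times E summed over its two temperatures, is 0.581, so target 44.1%. Both of my curves are still rising there, and I answer east.
- The forecast says east, with north 23% (17% to 30%) and east 26% (18% to 34%): “East is slightly ahead, but the margin is uncertain.” My east stands higher than that.
- The flask gives east, with north 20.5% and east 38.5%.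

    coupling partner + tight pair → target (k = 1060 M⁻¹ h⁻¹, Ea = 50.0 kJ mol⁻¹)
    tight pair ⇌ loose pair (K = 2.20, k = 1070 h⁻¹, Ea = 71.0 kJ mol⁻¹, ΔH = −90.0 kJ mol⁻¹)
    substrate ⇌ tight pair (K = 4.80 × 10⁻⁴, k = 1.12 h⁻¹, Ea = 93.0 kJ mol⁻¹, ΔH = −17.0 kJ mol⁻¹)
    substrate ⇌ dormant form (K = 1.56, k = 0.446 h⁻¹, Ea = 78.0 kJ mol⁻¹, ΔH = −19.0 kJ mol⁻¹)
    tight pair → side product (k = 1.07 h⁻¹, Ea = 97.0 kJ mol⁻¹)
    coupling partner + loose pair → isomer of the product (k = 826 M⁻¹ h⁻¹, Ea = 58.0 kJ mol⁻¹)
    (constants at 10 °C)

- Turned backwards, east's 38.5% means a capture number of 0.486, lower than my 0.581, a ratio of 0.836. The neighbouring flask is east with 0.23 M of coupling partner instead of 0.580 M. In my reckoning N goes with the charge, so I scale my east figure by the charge and by that ratio, which gives 0.193 and target 17.5%. That flask ends with 19.3% target.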